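**Retrosynthetic overview**

1. Target 29 ⇒ methoxy dioxane 27 (C3–CH2CO2Me bond: silyl ketene acetal on the C3 peroxycarbenium ion) ⇒ allyl dioxane 16 + allylic phosphate 24 (C9–C10 bond: hydroboration, then copper-catalysed anti-SN2' coupling, which also sets C10 and the E-alkene).
2. 16 ⇒ bis(peroxy ketal) 14 (C6–C7 bond: allylsilane on the C6 peroxycarbenium ion, trans to the C4 ethyl group; this sets the quaternary centre).
3. 14 ⇒ cyclobutene 9: O3/MeOH inserts O–O into C3=C6, so the four-membered carbocycle C3–C4–C5–C6 grows into the six-membered 1,2-dioxane, the only ring of the target (ring order: cyclobutane in step 1, dioxane in step 5).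
4. Enabling feature: in the dioxane ring the two oxygen-bearing carbons C3 and C6 are joined by the C4–C5 bridge, each carries a carbon substituent that can arrive as a π-nucleophile (CH2CO2Me at C3, the C7–C14 chain at C6), and C4 is the only other ring stereocentre; the ring is therefore a cyclobutene plus O2 at the acetal/ketal oxidation level.
5. 9 ⇒ achiral 3-ethylcyclobutanone 6 (enantiotopic α-CH2 groups told apart by a chiral lithium amide; this sets C4) ⇒ but-1-ene 1 + trichloroacetyl chloride 2; 24 ⇒ but-1-yne 17 + Weinreb amide 18.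

Key step: step 5

Remark 1: ring atoms of every 1,2-dioxane and of its precursors are numbered as in the target (O1, O2, C3–C6; side chain C7–C14), also where this is not the lowest-locant numbering.
Remark 2: the sense of induction in step 3 is set by the amide enantiomer, by analogy with chiral-amide deprotonation of 4-substituted cyclohexanones, and is to be established on the first run.
Remark 3: the catalyst enantiomer in step 8 is chosen by analogy with the transfer hydrogenation of aryl and alkynyl methyl ketones.

**Route**

Step 1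
Reactants: 1 but-1-ene; 2 trichloroacetyl chloride
Product: 4 2,2-dichloro-3-ethylcyclobutan-1-one (racemic), via dichloroketene 3 (not isolated)
Conditions: Zn(Cu) couple, Et2O/DME, 1 in excess (condensed), 0 → 25 °C, sealed vessel
Reagents that add atoms: none
Why: Thermal [2+2] cycloaddition of dichloroketene (generated from 2 by zinc) with the unactivated terminal alkene should be regioselective, the terminal CH2 bonding to the ketene carbonyl carbon so that the ethyl-bearing carbon lies next to CCl2; the stereocentre formed is racemic and disappears in step 2.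

Step 2
Reactants: 4 2,2-dichloro-3-ethylcyclobutan-1-one
Product: 6 3-ethylcyclobutan-1-one, via 2-chloro-3-ethylcyclobutan-1-one 5 (not isolated)
Conditions: Zn dust, AcOH, 25 → 60 °C
Reagents that add atoms: none
Why: Zinc-mediated reductive dechlorination of the α,α-dichloroketone through zinc enolates should remove both halogens and leave the achiral, mirror-symmetric cyclobutanone whose two α-methylene groups are enantiotopic.

Step 3
Reactants: 6 3-ethylcyclobutan-1-one
Product: 8 (3S)-3-ethylcyclobut-1-en-1-yl trifluoromethanesulfonate, via lithium enolate 7 (not isolated)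
Conditions: C2-symmetric bis(1-phenylethyl)amine·HCl (enantiomer giving the S enolate), n-BuLi (2 equiv), THF, −78 → 0 °C; 6, −100 °C; then N-(5-chloropyridin-2-yl)bis(trifluoromethanesulfonimide), −100 → −20 °C
Reagents that add atoms: N-(5-chloropyridin-2-yl)bis(trifluoromethanesulfonimide) (Comins reagent), FC(F)(F)S(=O)(=O)N(c1ccc(Cl)cn1)S(=O)(=O)C(F)(F)F; lithium bis(1-phenylethyl)amide (supplies only the lithium of 7; amide stereochemistry not shown), [Li+].CC(c1ccccc1)[N-]C(C)c1ccccc1
Why: Enantioselective deprotonation by the C2-symmetric chiral lithium amide in the presence of LiCl should select one of the two enantiotopic α-methylene groups, and O-sulfonylation of the enolate with the Comins reagent before proton exchange can scramble it fixes that choice as the position of the double bond, which makes the ethyl-bearing ring carbon (the future C4) a stereocentre of S configuration under reagent control.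

Step 4
Reactants: 8 (3S)-3-ethylcyclobut-1-en-1-yl trifluoromethanesulfonate
Product: 9 (3S)-1,3-diethylcyclobut-1-ene
Conditions: EtMgBr (1.5 equiv), Fe(acac)3 (5 mol %), THF/NMP, −30 °C; distilled and carried on as a solution
Reagents that add atoms: ethylmagnesium bromide, CC[Mg]Br
Why: Iron-catalysed Kumada-type cross-coupling of alkenyl triflates with alkyl Grignard reagents is fast at low temperature and outruns β-hydride elimination, so ethyl should replace triflate at the future C6 without migration of the double bond or change at the allylic stereocentre.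

Step 5
Reactants: 9 (3S)-1,3-diethylcyclobut-1-ene
Product: 14 (4S)-4,6-diethyl-3,6-dimethoxy-1,2-dioxane (C3/C6 epimer mixture), via primary ozonide 10 (not isolated), via carbonyl oxide 11 (not isolated), via methoxy hydroperoxide 12 (not isolated), via dioxanol 13 (not isolated)
Conditions: O3, CH2Cl2/MeOH 5:1, −78 °C; N2 purge; then HC(OMe)3, PPTS (cat.), −78 → 20 °C
Reagents that add atoms: ozone, [O-][O+]=O; methanol, CO; trimethyl orthoformate, COC(OC)OC
Why: Ozone adds as a 1,3-dipole to the strained trisubstituted C3=C6 bond, the primary ozonide 10 fragments (Criegee mechanism) to carbonyl oxide 11 with its carbonyl partner held two carbons away, methanol intercepts the carbonyl oxide as α-methoxy hydroperoxide 12, and the hydroperoxide adds to the tethered carbonyl group to give dioxanol 13, which acid-catalysed exchange with trimethyl orthoformate converts into the bis(peroxy ketal) 14. The closest known reaction type is the ozonolysis of cyclobutenes in methanol to 3,6-dialkoxy-1,2-dioxanes (solvent capture of the carbonyl oxide followed by hemiperacetal closure). The only ring closed is the 1,2-dioxane, by 6-exo-trig addition of the hydroperoxide oxygen to C=O, so that the four ring carbons of the cyclobutene and two oxygen atoms of ozone become the six-membered ring. C3 and C6 are created as acetal and ketal centres without control, which is intended because both are ionised later (steps 6 and 12), while the existing C4 stereocentre takes part in no bond change. The step needs only chemoselectivity and ring-size selectivity: 9 has a single π bond, both directions of primary-ozonide cleavage converge on 14, and the C4–C5 two-carbon tether makes six-ring closure faster than oligomeric peroxide formation, with methanol suppressing the bicyclic ozonide.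

Step 6
Reactants: 14 (4S)-4,6-diethyl-3,6-dimethoxy-1,2-dioxane
Product: 16 (4S,6S)-4,6-diethyl-3-methoxy-6-(prop-2-en-1-yl)-1,2-dioxane (C3 epimers), via peroxycarbenium triflate 15 (not isolated)
Conditions: CH2=CHCH2SiMe3 (1.3 equiv), Me3SiOTf (0.2 equiv), CH2Cl2, −78 °C; Et3N quench
Reagents that add atoms: allyltrimethylsilane, C=CC[Si](C)(C)C; trimethylsilyl trifluoromethanesulfonate (supplies only the counter-ion of 15), C[Si](C)(C)OS(=O)(=O)C(F)(F)F
Why: Hosomi–Sakurai-type allylation of a peroxycarbenium ion: the tertiary peroxyketal carbon C6 ionises far more readily than the secondary peroxyacetal carbon C3, and the allylsilane should attack cation 15 axially on the half-chair that keeps the C4 ethyl group pseudo-equatorial (the other chair-like approach would create a 1,3-diaxial allyl/ethyl contact), so allyl enters trans to the C4 ethyl group and the quaternary centre C6 is set as S by substrate control from C4.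

Step 7
Reactants: 17 but-1-yne; 18 N-methoxy-N-methylpropanamide
Product: 21 hept-4-yn-3-one, via but-1-yn-1-yllithium 19 (not isolated), via lithium hemiaminal adduct 20 (not isolated)
Conditions: n-BuLi, THF, −78 °C; then 18, −78 → 0 °C; aq NH4Cl
Reagents that add atoms: n-butyllithium (supplies only the lithium of 19 and 20), [Li]CCCC
Why: Acylation of a lithium acetylide with a Weinreb amide stops at the ketone because the chelated tetrahedral adduct 20 is stable until aqueous work-up.

Step 8
Reactants: 21 hept-4-yn-3-one
Product: 22 (3R)-hept-4-yn-3-ol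
Conditions: RuCl[(R,R)-TsDPEN](p-cymene) (1 mol %), KOH (cat.), i-PrOH, 25 °C
Reagents that add atoms: none
Why: Noyori asymmetric transfer hydrogenation reduces alkynyl ketones at the carbonyl group only, and with the alkynyl group as the π-substituent recognised by the catalyst the (R,R)-configured complex should give the R carbinol under catalyst control.

Step 9
Reactants: 22 (3R)-hept-4-yn-3-ol
Product: 23 (3R,4Z)-hept-4-en-3-ol
Conditions: H2 (1 atm), Pd/CaCO3 poisoned with Pb(OAc)2 (Lindlar catalyst), quinoline, hexane, 20 °C
Reagents that add atoms: none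
Why: Lindlar semi-hydrogenation delivers hydrogen syn to the alkyne from the poisoned palladium surface and stops at the Z-alkene, leaving the carbinol stereocentre untouched.

Step 10
Reactants: 23 (3R,4Z)-hept-4-en-3-ol
Product: 24 diethyl (3R,4Z)-hept-4-en-3-yl phosphate
Conditions: ClP(O)(OEt)2, pyridine, DMAP (cat.), CH2Cl2, 0 → 20 °C
Reagents that add atoms: diethyl chlorophosphate, CCOP(=O)(Cl)OCC
Why: O-Phosphorylation of the secondary alcohol under nucleophilic catalysis does not break the C–O bond, so the allylic phosphate is formed with retention of the R configuration and of the Z geometry.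

Step 11
Reactants: 16 (4S,6S)-4,6-diethyl-3-methoxy-6-(prop-2-en-1-yl)-1,2-dioxane; 24 diethyl (3R,4Z)-hept-4-en-3-yl phosphate
Product: 27 (4S,6S)-4,6-diethyl-6-[(4R,5E)-4-ethyloct-5-en-1-yl]-3-methoxy-1,2-dioxane (C3 epimers), via alkylborane 25 (not isolated), via alkylborate 26 (not isolated)
Conditions: 9-BBN dimer (0.5 equiv), THF, 0 → 25 °C; then KOt-Bu (1.0 equiv), CuOAc (10 mol %), 24 (1.3 equiv), THF, 25 → 50 °C
Reagents that add atoms: 9-borabicyclo[3.3.1]nonane (boron only in 25 and 26; hydrogen in 27), C1CC2CCCC(C1)B2; potassium tert-butoxide (only in 26), CC(C)(C)[O-].[K+]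
Why: Anti-Markovnikov hydroboration of the terminal alkene with 9-BBN followed by copper-catalysed γ-selective allyl–alkyl coupling of the alkylborate with the secondary (Z)-allylic phosphate should proceed by anti-SN2' attack on the conformer whose carbinol hydrogen eclipses the double bond (allylic 1,3-strain), so that the R configuration of the C–O carbon is transferred to the new C10 stereocentre (R) and the new double bond is E, while the dialkyl peroxide, which has no O–H bond, cannot trigger the usual borane oxidation.

Step 12
Reactants: 27 (4S,6S)-4,6-diethyl-6-[(4R,5E)-4-ethyloct-5-en-1-yl]-3-methoxy-1,2-dioxane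
Product: 29 methyl 2-[(3S,4S,6S)-4,6-diethyl-6-[(4R,5E)-4-ethyloct-5-en-1-yl]-1,2-dioxan-3-yl]acetate, via peroxycarbenium triflate 28 (not isolated)
Conditions: CH2=C(OMe)OSiMe2t-Bu (2 equiv), Me3SiOTf (0.3 equiv), CH2Cl2, −78 → −40 °C; Et3N quench
Reagents that add atoms: 1-(tert-butyldimethylsilyloxy)-1-methoxyethene, C=C(OC)O[Si](C)(C)C(C)(C)C; trimethylsilyl trifluoromethanesulfonate (supplies only the counter-ion of 28), C[Si](C)(C)OS(=O)(=O)C(F)(F)F
Why: Mukaiyama-type addition of a silyl ketene acetal to the secondary peroxycarbenium ion 28 should occur by axial attack on the half-chair in which the C4 and C6 ethyl groups are pseudo-equatorial (the inverted half-chair would place the C4 ethyl group syn-axial to the C6 ethyl group), so that the acetate arm enters cis to the C4 ethyl group and trans to the C6 side chain, setting C3 as S under substrate control.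

**Compound list**

1 | but-1-ene | C=CCC | starting material
2 | trichloroacetyl chloride | ClC(Cl)(Cl)C(Cl)=O | starting material
3 | dichloroketene | ClC(Cl)=C=O | intermediate
4 | 2,2-dichloro-3-ethylcyclobutan-1-one (racemic) | CCC1CC(=O)C1(Cl)Cl | intermediate
5 | 2-chloro-3-ethylcyclobutan-1-one | CCC1CC(=O)C1Cl | intermediate
6 | 3-ethylcyclobutan-1-one | CCC1CC(=O)C1 | intermediate
7 | lithium (3S)-3-ethylcyclobut-1-en-1-olate | [Li]OC1=C[C@@H](CC)C1 | intermediate
8 | (3S)-3-ethylcyclobut-1-en-1-yl trifluoromethanesulfonate | FC(F)(F)S(=O)(=O)OC1=C[C@@H](CC)C1 | intermediate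
9 | (3S)-1,3-diethylcyclobut-1-ene | CCC1=C[C@@H](CC)C1 | intermediate
10 | primary ozonide (6S)-1,6-diethyl-2,3,4-trioxabicyclo[3.2.0]heptane | CC[C@H]1CC2(CC)OOOC12 | intermediate
11 | carbonyl oxide (2S)-2-ethyl-4-oxohexanal O-oxide | CCC(=O)C[C@H](CC)C=[O+][O-] | intermediate
12 | (5S)-5-[hydroperoxy(methoxy)methyl]heptan-3-one | CCC(=O)C[C@H](CC)C(OC)OO | intermediate
13 | (4S)-4,6-diethyl-3-methoxy-1,2-dioxan-6-ol | COC1OOC(O)(CC)C[C@@H]1CC | intermediate
14 | (4S)-4,6-diethyl-3,6-dimethoxy-1,2-dioxane | COC1OOC(CC)(OC)C[C@@H]1CC | intermediate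
15 | peroxycarbenium triflate (4S)-4,6-diethyl-3-methoxy-1,2-dioxan-6-ylium trifluoromethanesulfonate | CCC1=[O+]OC(OC)[C@@H](CC)C1.[O-]S(=O)(=O)C(F)(F)F | intermediate
16 | (4S,6S)-4,6-diethyl-3-methoxy-6-(prop-2-en-1-yl)-1,2-dioxane | C=CC[C@@]1(CC)C[C@H](CC)C(OC)OO1 | intermediate
17 | but-1-yne | CCC#C | starting material
18 | N-methoxy-N-methylpropanamide | CCC(=O)N(C)OC | starting material
19 | but-1-yn-1-yllithium | CCC#C[Li] | intermediate
20 | lithium 3-[methoxy(methyl)amino]hept-4-yn-3-olate | CCC#CC(CC)(O[Li])N(C)OC | intermediate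
21 | hept-4-yn-3-one | CCC#CC(=O)CC | intermediate
22 | (3R)-hept-4-yn-3-ol | CC[C@@H](O)C#CCC | intermediate
23 | (3R,4Z)-hept-4-en-3-ol | CC[C@@H](O)/C=C\CC | intermediate
24 | diethyl (3R,4Z)-hept-4-en-3-yl phosphate | CC[C@@H](OP(=O)(OCC)OCC)/C=C\CC | intermediate
25 | alkylborane 9-{3-[(4S,6S)-4,6-diethyl-3-methoxy-1,2-dioxan-6-yl]propyl}-9-borabicyclo[3.3.1]nonane | C1CC2CCCC(C1)B2CCC[C@@]1(CC)C[C@H](CC)C(OC)OO1 | intermediate
26 | alkylborate: potassium tert-butoxide adduct of 25 | CC(C)(C)O[B-]1(CCC[C@@]2(CC)C[C@H](CC)C(OC)OO2)C2CCCC1CCC2.[K+] | intermediate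
27 | (4S,6S)-4,6-diethyl-6-[(4R,5E)-4-ethyloct-5-en-1-yl]-3-methoxy-1,2-dioxane | CC/C=C/[C@H](CC)CCC[C@@]1(CC)C[C@H](CC)C(OC)OO1 | intermediate
28 | peroxycarbenium triflate (4S,6S)-4,6-diethyl-6-[(4R,5E)-4-ethyloct-5-en-1-yl]-1,2-dioxan-3-ylium trifluoromethanesulfonate | CC/C=C/[C@H](CC)CCC[C@@]1(CC)C[C@H](CC)C=[O+]O1.[O-]S(=O)(=O)C(F)(F)F | intermediate
29 | methyl 2-[(3S,4S,6S)-4,6-diethyl-6-[(4R,5E)-4-ethyloct-5-en-1-yl]-1,2-dioxan-3-yl]acetate | CC/C=C/[C@H](CC)CCC[C@@]1(CC)C[C@H](CC)[C@H](CC(=O)OC)OO1 | target

**Totals**

Total step count: 12. Longest linear sequence: 8 steps (steps 1–6, 11, 12); the side-chain fragment 24 takes 4 steps (7–10).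

**Steps most likely to fail**

1. Step 11. The O–O bond may be cleaved reductively by alkylcopper or copper alkoxide species, or the peroxyacetal may fragment under base, before the allylic substitution takes place. The fallback sets out from 16 and returns at 27, and keeps organocopper and alkoxide reagents away from the peroxide. Cross-metathesis of 16 with (2R)-tert-butyl[(2-ethylbut-3-en-1-yl)oxy]dimethylsilane F1 (to be made separately by asymmetric SN2' ethylation of the (E)-4-chlorobut-2-enyl silyl ether with EtMgBr, CuBr·SMe2 and a chiral phosphoramidite) under second-generation Grubbs catalyst (H2IMes)(PCy3)Cl2Ru=CHPh would give the disubstituted alkene (4S,6S)-6-[(2E,4R)-5-(tert-butyldimethylsilyloxy)-4-ethylpent-2-en-1-yl]-4,6-diethyl-3-methoxy-1,2-dioxane F2. Diimide (2-nitrobenzenesulfonyl hydrazide, Et3N) would saturate C8=C9 without touching O–O to give the silyl ether (4S,6S)-6-[(4R)-5-(tert-butyldimethylsilyloxy)-4-ethylpentyl]-4,6-diethyl-3-methoxy-1,2-dioxane F3. Bu4NF would free the alcohol (2R)-5-[(4S,6S)-4,6-diethyl-3-methoxy-1,2-dioxan-6-yl]-2-ethylpentan-1-ol F4, and Dess–Martin periodinane would give the aldehyde (2R)-5-[(4S,6S)-4,6-diethyl-3-methoxy-1,2-dioxan-6-yl]-2-ethylpentanal F5. Julia–Kocienski olefination of F5 with 1-phenyl-5-(propylsulfonyl)-1H-tetrazole and KN(SiMe3)2 at −78 °C would then build the E-alkene of 27.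

2. Step 6. Ionisation may occur at both acetal carbons or at the ring C–O bond, leading to double allylation or ring opening, and the normalisation to the bis(methoxy) compound in step 5 may be incomplete. The fallback sets out from 9 and returns at 16, and offers only one ionisable position at a time. Ozonolysis of 9 in CH2Cl2 without methanol would give the bicyclic ozonide (5S)-1,5-diethyl-2,3,7-trioxabicyclo[2.2.1]heptane F6, in which the dioxane ring is already present and bridged by one oxygen. SnCl4 and allyltrimethylsilane at −78 °C would open only the tertiary C6–O bond of the ether bridge and, by the same axial attack, give (4S,6S)-4,6-diethyl-6-(prop-2-en-1-yl)-1,2-dioxan-3-ol F7. Its hemiperacetal hydroxyl would then be exchanged for methoxy (HC(OMe)3, PPTS, MeOH) to reach 16.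

3. Step 12. Facial selectivity at C3 may be poor (arm entering trans to the C4 ethyl group), or the cation may lose the C4 proton, which would cause elimination or epimerisation at C4.

**Further compounds**

F1 | step 11 | (2R)-tert-butyl[(2-ethylbut-3-en-1-yl)oxy]dimethylsilane | C=C[C@@H](CC)CO[Si](C)(C)C(C)(C)C
F2 | step 11 | (4S,6S)-6-[(2E,4R)-5-(tert-butyldimethylsilyloxy)-4-ethylpent-2-en-1-yl]-4,6-diethyl-3-methoxy-1,2-dioxane | CC(C)(C)[Si](C)(C)OC[C@H](CC)/C=C/C[C@@]1(CC)C[C@H](CC)C(OC)OO1
F3 | step 11 | (4S,6S)-6-[(4R)-5-(tert-butyldimethylsilyloxy)-4-ethylpentyl]-4,6-diethyl-3-methoxy-1,2-dioxane | CC(C)(C)[Si](C)(C)OC[C@H](CC)CCC[C@@]1(CC)C[C@H](CC)C(OC)OO1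
F4 | step 11 | (2R)-5-[(4S,6S)-4,6-diethyl-3-methoxy-1,2-dioxan-6-yl]-2-ethylpentan-1-ol | OC[C@H](CC)CCC[C@@]1(CC)C[C@H](CC)C(OC)OO1
F5 | step 11 | (2R)-5-[(4S,6S)-4,6-diethyl-3-methoxy-1,2-dioxan-6-yl]-2-ethylpentanal | O=C[C@H](CC)CCC[C@@]1(CC)C[C@H](CC)C(OC)OO1
F6 | step 6 | (5S)-1,5-diethyl-2,3,7-trioxabicyclo[2.2.1]heptane | CC[C@H]1CC2(CC)OOC1O2
F7 | step 6 | (4S,6S)-4,6-diethyl-6-(prop-2-en-1-yl)-1,2-dioxan-3-ol | C=CC[C@@]1(CC)C[C@H](CC)C(O)OO1
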